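80.0 % of the electrophile charged is the share that the nucleophile can turn into target, one molecule for one. This share is called here the ceiling, and the nucleophile, charged at 0.640 M against 0.80 M of electrophile, is the limiting reagent.

| setting | Friday's | Sunday's | Monday's | teal | grey | amber |
|---|---|---|---|---|---|---|
| electrophile | 0.80 M | 0.80 M | 0.80 M | 0.80 M | 0.80 M | 0.80 M |
| nucleophile | 0.64 M | 0.64 M | 0.64 M | 0.640 M | 0.640 M | 0.640 M |
| free base | 1.8 M | 2.2 M | 2.8 M | 1.60 M | 2.10 M | 2.70 M |
| remark | run made earlier | run made earlier | run made earlier |  |  |  |
| time |  |  |  | 30 min | 30 min | 30 min |

| run | time / min | electrophile / % | target / % |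
|---|---|---|---|
| Friday's | 1.33 | 25.0 | 71.6 |
| Friday's | 4.00 | 18.4 | 76.4 |
| Friday's | 8.00 | 16.9 | 76.6 |
| Friday's | 10.0 | 17.2 | 76.2 |
| Friday's | 15.0 | 14.0 | 75.2 |
| Sunday's | 3.00 | 18.2 | 78.6 |
| Sunday's | 6.00 | 17.5 | 75.9 |
| Sunday's | 10.0 | 15.3 | 76.6 |
| Sunday's | 12.0 | 16.2 | 74.1 |
| Sunday's | 15.0 | 15.5 | 74.9 |
| Monday's | 1.33 | 20.8 | 75.7 |
| Monday's | 2.50 | 18.3 | 77.6 |
| Monday's | 4.00 | 18.8 | 79.5 |
| Monday's | 8.00 | 16.1 | 77.4 |
| Monday's | 15.0 | 15.1 | 76.4 |

(standard deviation of a reading: 1 percentage point)

* part of the electrophile that has reacted at the end, teal
* part of the electrophile that has reacted at the end, grey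
* part of the electrophile that has reacted at the end, amber
* what raising the concentration of free base from its lowest to its highest value here does to the part of the electrophile that has reacted (changes below 5 percentage points count as none) (no change / it falls / it rises)

- percentages count the electrophile that a species holds: one side product counts as two
- target is meant together with its crystals
- solid, in amounts per volume of the solution: crystals
- the numbers in the tables scatter by 1 percentage point (one standard deviation)
- reactions considered so far: electrophile + nucleophile -> acid set free + target; nucleophile + acid set free <-> protonated nucleophile; acid set free + free base <-> salt of the base; crystals <-> target; electrophile + target -> side product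

In the first instants a molecule of electrophile meets nucleophile and becomes target, while the acid set free can pass to the free base. Even teal's 1.60 M of free base is 2.50 times the 0.640 M of acid that the nucleophile can release. Friday's run already reads 25.0 % electrophile at 1.33 min and 18.4 % at 4.00 min, close to the 20.0 % above the ceiling.

In the middle, a remaining molecule has the other fork: it can meet target and give side product. One side product counts as two, because it holds one electrophile and one target. So the part reacted is the ceiling plus the side product's percentage divided by two, and target falls by that same quotient.

By the end, the last readings at 15.0 min are 14.0 %, 15.5 % and 15.1 % of electrophile, with free base rising from 1.8 M to 2.8 M. They differ by at most 1.5 percentage points at a scatter of 1 point, and their mean is 14.9 %. The start of the flask can't serve as the base of a decay, since the electrophile still reads above the ceiling's remainder at 1.33 min, so the slow stretch is taken from the readings at 4.00 min, 18.4 % on Friday and 18.8 % on Monday, with mean 18.6 %. From there to the last readings, over 11.0 min, the remainder shrinks by a factor of 0.799, a figure that carries the scatter of the readings. If the crystals hold dissolved target steady, the remainder shrinks by that same factor in each such interval. The reckoning made here therefore gives 89.0 % reacted at 30 min in teal, grey and amber.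

The forecast is a little lower, with 88 %, 88 % and 88 % and the trend "no change", and it holds that “Every base level, including 1.6 M, exceeds the 0.64 M of acid that can form, so the nucleophile is never held up as its protonated form.”

The flasks give 87.9 % in teal, 87.9 % in grey and 87.9 % in amber, a change of −0.063 points across the free base, so the trend is "no change".

    electrophile + nucleophile → acid set free + target (k = 0.559 L mol⁻¹ s⁻¹)
    nucleophile + acid set free ⇌ protonated nucleophile, settled at all times (K = 131 L mol⁻¹)
    acid set free + free base ⇌ salt of the base (K = 342 L mol⁻¹, k = 0.110 L mol⁻¹ s⁻¹)
    crystals ⇌ target, rate k4*(cs4 - [target]) while solid is left; crystals form when [target] > cs4 (solubility = 42.0 mM, k = 0.710 s⁻¹)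
    electrophile + target → side product (k = 0.00620 L mol⁻¹ s⁻¹)

Amber's first step had half its turnover behind it by 0.0793 min, and teal's nucleophile stood under a fiftieth of its charge by 1.25 min. At 30.0 min amber held 12.1 % electrophile, 72.1 % target and 15.8 % side product, and the ceiling plus that side product divided by two gives 87.9 %. The same flask with 0.38 M of nucleophile has a ceiling of 47.5 %. Its 39.6 % of side product brings the sum to 67.3 %, and that flask stands at 67.3 % reacted.

(The runs are simulated with constants of no real substance; noise was put on by code.)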